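**Plan**

- Retrosynthesis: the five phenols are masked as MOM ethers. The ring B cinnamate C=C is cut first (aldehyde plus the malonate half-ester of the ring C lactate). Next comes the bond between the vinylic CH and catechol ring A, then the terminal CH2 of the acrylate, and last the ring B O–C(α) bond.
- Enabling feature: the trisubstituted alkene has an α-carbon carrying the methyl ester and the ring B ether oxygen, and a β-CH carrying ring A. It is a β-arylated 2-aryloxyacrylate, which is what Heck arylation at the free CH2 of a terminal 2-aryloxyacrylate gives.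
- Forward: the ring B aldehyde is mono-protected, O-alkylated by carbenoid insertion and methylenated. Ring A is then attached by the Heck reaction, the ring C lactate is joined through the cinnamate, and all acetals are removed. No ring is formed; the three benzene rings are bought.
- Stereochemistry: the single R stereocentre comes unchanged from (R)-danshensu. The Z enol ether alkene comes from the Heck β-hydride elimination and the E cinnamate from the Doebner decarboxylative condensation.

Key step: step 6

Assumption: (R)-danshensu is used as the free acid (a sodium salt would be acidified first); the racemic phosphonate carbon of 5 is planarised in step 4 and has no consequence.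

**Route**

Step 1
Reactants: 1 3,4-dihydroxybenzaldehyde
Product: 2 3-hydroxy-4-(methoxymethoxy)benzaldehyde
Conditions: MOMCl (1.05 equiv), K2CO3 (1.1 equiv), acetone, 0 °C to rt
Reagents that add atoms: chloromethyl methyl ether (MOMCl), COCCl
Why: Williamson etherification: the 4-OH para to the formyl group is the more acidic phenol, so one equivalent of K2CO3 should form that phenoxide preferentially and deliver the 4-O-MOM ether, leaving the 3-OH free for step 3.

Step 2
Reactants: 3 trimethyl phosphonoacetate
Product: 4 trimethyl diazophosphonoacetate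
Conditions: p-ABSA (1.1 equiv), DBU (1.2 equiv), MeCN, 0 °C to rt
Reagents that add atoms: 4-acetamidobenzenesulfonyl azide (p-ABSA), CC(=O)Nc1ccc(cc1)S(=O)(=O)N=[N+]=[N-]
Why: Regitz diazo transfer: DBU deprotonates the doubly activated methylene and the carbanion takes the terminal N2 unit of the sulfonyl azide, releasing the sulfonamide.

Step 3
Reactants: 2 3-hydroxy-4-(methoxymethoxy)benzaldehyde; 4 trimethyl diazophosphonoacetate
Product: 5 methyl 2-(dimethoxyphosphoryl)-2-[5-formyl-2-(methoxymethoxy)phenoxy]acetate (racemic)
Conditions: Rh2(OAc)4 (1 mol %), toluene, 80 °C, slow addition of 4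
Reagents that add atoms: none
Why: Rhodium carbenoid O–H insertion: Rh2(OAc)4 decomposes 4 to an electrophilic carbenoid that the phenol oxygen captures (oxonium ylide, then proton shift) faster than the weakly nucleophilic formyl oxygen, a standard way to make 2-aryloxy phosphonoacetates; the new phosphonate-bearing carbon is racemic and is planarised in step 4.

Step 4
Reactants: 5 methyl 2-(dimethoxyphosphoryl)-2-[5-formyl-2-(methoxymethoxy)phenoxy]acetate
Product: 6 methyl 2-[5-formyl-2-(methoxymethoxy)phenoxy]acrylate
Conditions: 37% aq. HCHO (5 equiv), K2CO3 (2 equiv), THF–H2O, 0 °C to rt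
Reagents that add atoms: formaldehyde, C=O
Why: Horner–Wadsworth–Emmons methylenation: the stabilised phosphonate anion formed by K2CO3 adds to formaldehyde, which is far more electrophilic and in large excess relative to the aryl aldehyde, and loss of dimethyl phosphate gives the terminal 2-aryloxyacrylate.

Step 5
Reactants: 7 4-bromocatechol
Product: 8 4-bromo-1,2-bis(methoxymethoxy)benzene
Conditions: NaH (2.4 equiv), MOMCl (2.4 equiv), DMF, 0 °C to rt
Reagents that add atoms: chloromethyl methyl ether (MOMCl), COCCl
Why: Double Williamson etherification of the catechol dianion with MOMCl, a routine protection that is stable to the later palladium, base and amine conditions.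

Step 6
Reactants: 6 methyl 2-[5-formyl-2-(methoxymethoxy)phenoxy]acrylate; 8 4-bromo-1,2-bis(methoxymethoxy)benzene
Product: 9 methyl (Z)-3-[3,4-bis(methoxymethoxy)phenyl]-2-[5-formyl-2-(methoxymethoxy)phenoxy]acrylate
Conditions: Pd2(dba)3 (2.5 mol %), [(t-Bu)3PH]BF4 (10 mol %), Cy2NMe (1.5 equiv), 1,4-dioxane, 80 °C
Reagents that add atoms: none
Why: Zerovalent palladium formed from Pd2(dba)3 and P(t-Bu)3 inserts into the C–Br bond of 8, the arylpalladium bromide adds syn across the alkene of 6 with ring A delivered to the unsubstituted CH2 terminus and palladium to the carbon carrying the aryloxy and ester groups, and syn β-hydride elimination from the new benzylic CH2 releases 9 while Cy2NMe takes up HBr and returns the catalyst. The closest known reactions are Mizoroki–Heck arylations of captodative 2-acetamido- and 2-acyloxy-substituted acrylic systems and of methacrylates with aryl bromides, which give β-aryl trisubstituted alkenes. No ring is closed and no stereocentre is created; the new stereochemical element is the alkene geometry. The step needs regioselectivity, secured because the CH2 terminus is the only sterically open position and is also the β-carbon of the acrylate, and because the tertiary alkylpalladium intermediate has only the benzylic pair of β-hydrogens and no β-leaving group, so a single elimination is possible. The Z geometry should follow from the elimination conformer that keeps ring A anti to the methyl ester, the preference that gives Z dehydroamino esters, and it is also the more stable arrangement. The aldehyde, the MOM acetals and the methyl ester are spectators under these conditions.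

Step 7
Reactants: 10 (R)-3-(3,4-dihydroxyphenyl)lactic acid ((R)-danshensu)
Product: 11 methyl (R)-3-(3,4-dihydroxyphenyl)-2-hydroxypropanoate
Conditions: MeOH, p-TsOH·H2O (5 mol %), 65 °C, Ar
Reagents that add atoms: methanol, CO
Why: Fischer esterification under catalytic acid; the C–O and C–H bonds at the stereocentre are not touched, so the R configuration is retained.

Step 8
Reactants: 11 methyl (R)-3-(3,4-dihydroxyphenyl)-2-hydroxypropanoate
Product: 12 methyl (R)-3-[3,4-bis(methoxymethoxy)phenyl]-2-hydroxypropanoate
Conditions: MOMCl (2.3 equiv), K2CO3 (3 equiv), acetone, 0 °C to rt, Ar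
Reagents that add atoms: chloromethyl methyl ether (MOMCl), COCCl
Why: Chemoselective Williamson etherification: K2CO3 ionises only the two phenols, so the secondary α-hydroxy ester stays free and its stereocentre is not enolised under these mild conditions.

Step 9
Reactants: 12 methyl (R)-3-[3,4-bis(methoxymethoxy)phenyl]-2-hydroxypropanoate
Product: 13 3-{[(2R)-3-[3,4-bis(methoxymethoxy)phenyl]-1-methoxy-1-oxopropan-2-yl]oxy}-3-oxopropanoic acid
Conditions: Meldrum's acid (1.2 equiv), toluene, 90 °C
Reagents that add atoms: Meldrum's acid (2,2-dimethyl-1,3-dioxane-4,6-dione), CC1(C)OC(=O)CC(=O)O1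
Why: Alcoholysis of Meldrum's acid: on heating, the secondary alcohol acylates at a ring carbonyl and acetone is expelled to give the malonic half-ester, with the C–O bond at the stereocentre intact.

Step 10
Reactants: 9 methyl (Z)-3-[3,4-bis(methoxymethoxy)phenyl]-2-[5-formyl-2-(methoxymethoxy)phenoxy]acrylate; 13 3-{[(2R)-3-[3,4-bis(methoxymethoxy)phenyl]-1-methoxy-1-oxopropan-2-yl]oxy}-3-oxopropanoic acid
Product: 15 methyl (Z)-3-[3,4-bis(methoxymethoxy)phenyl]-2-[5-[(E)-3-{[(2R)-3-[3,4-bis(methoxymethoxy)phenyl]-1-methoxy-1-oxopropan-2-yl]oxy}-3-oxoprop-1-en-1-yl]-2-(methoxymethoxy)phenoxy]acrylate, via arylidenemalonic half-acid 14 (not isolated)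
Conditions: pyridine, piperidine (0.2 equiv), 55 °C
Reagents that add atoms: none
Why: Knoevenagel–Doebner condensation: piperidine-catalysed condensation of the aldehyde with the malonic half-ester gives the arylidenemalonic half-acid, whose decarboxylation in pyridine should give the E cinnamate, as in established syntheses of rosmarinic acid-type esters, without disturbing the α-acyloxy ester stereocentre.

Step 11
Reactants: 15 the penta-MOM ether of the target
Product: 16 methyl (Z)-3-(3,4-dihydroxyphenyl)-2-[2-hydroxy-5-[(E)-3-{[(2R)-3-(3,4-dihydroxyphenyl)-1-methoxy-1-oxopropan-2-yl]oxy}-3-oxoprop-1-en-1-yl]phenoxy]acrylate (CNP0178751.1)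
Conditions: HCl (1.25 M in MeOH), THF, 0 °C to rt
Reagents that add atoms: none
Why: Acid-catalysed transacetalisation: the five aryl MOM acetals are protonated and exchanged to methanol as dimethoxymethane at room temperature, conditions under which methyl esters, the conjugated secondary cinnamate and the ester-deactivated aryl enol ether should persist.

**Compound list**

1 | 3,4-dihydroxybenzaldehyde | O=Cc1ccc(O)c(O)c1 | starting material
2 | 3-hydroxy-4-(methoxymethoxy)benzaldehyde | O=Cc1ccc(OCOC)c(O)c1 | intermediate
3 | trimethyl phosphonoacetate | COC(=O)CP(=O)(OC)OC | starting material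
4 | trimethyl diazophosphonoacetate | COC(=O)C(=[N+]=[N-])P(=O)(OC)OC | intermediate
5 | methyl 2-(dimethoxyphosphoryl)-2-[5-formyl-2-(methoxymethoxy)phenoxy]acetate (racemic) | COC(=O)C(Oc1cc(C=O)ccc1OCOC)P(=O)(OC)OC | intermediate
6 | methyl 2-[5-formyl-2-(methoxymethoxy)phenoxy]acrylate | C=C(Oc1cc(C=O)ccc1OCOC)C(=O)OC | intermediate
7 | 4-bromocatechol | Oc1ccc(Br)cc1O | starting material
8 | 4-bromo-1,2-bis(methoxymethoxy)benzene | COCOc1ccc(Br)cc1OCOC | intermediate
9 | methyl (Z)-3-[3,4-bis(methoxymethoxy)phenyl]-2-[5-formyl-2-(methoxymethoxy)phenoxy]acrylate | COC(=O)/C(=C/c1ccc(OCOC)c(OCOC)c1)Oc1cc(C=O)ccc1OCOC | intermediate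
10 | (R)-3-(3,4-dihydroxyphenyl)lactic acid ((R)-danshensu) | O=C(O)[C@H](O)Cc1ccc(O)c(O)c1 | starting material
11 | methyl (R)-3-(3,4-dihydroxyphenyl)-2-hydroxypropanoate | COC(=O)[C@H](O)Cc1ccc(O)c(O)c1 | intermediate
12 | methyl (R)-3-[3,4-bis(methoxymethoxy)phenyl]-2-hydroxypropanoate | COC(=O)[C@H](O)Cc1ccc(OCOC)c(OCOC)c1 | intermediate
13 | 3-{[(2R)-3-[3,4-bis(methoxymethoxy)phenyl]-1-methoxy-1-oxopropan-2-yl]oxy}-3-oxopropanoic acid | COC(=O)[C@H](OC(=O)CC(=O)O)Cc1ccc(OCOC)c(OCOC)c1 | intermediate
14 | arylidenemalonic half-acid from 9 and 13 (ArCH=C(CO2H)CO2R, alkene geometry not defined; not isolated) | COC(=O)/C(=C/c1ccc(OCOC)c(OCOC)c1)Oc1cc(C=C(C(=O)O)C(=O)O[C@H](Cc2ccc(OCOC)c(OCOC)c2)C(=O)OC)ccc1OCOC | intermediate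
15 | methyl (Z)-3-[3,4-bis(methoxymethoxy)phenyl]-2-[5-[(E)-3-{[(2R)-3-[3,4-bis(methoxymethoxy)phenyl]-1-methoxy-1-oxopropan-2-yl]oxy}-3-oxoprop-1-en-1-yl]-2-(methoxymethoxy)phenoxy]acrylate | COC(=O)/C(=C/c1ccc(OCOC)c(OCOC)c1)Oc1cc(/C=C/C(=O)O[C@H](Cc2ccc(OCOC)c(OCOC)c2)C(=O)OC)ccc1OCOC | intermediate
16 | methyl (Z)-3-(3,4-dihydroxyphenyl)-2-[2-hydroxy-5-[(E)-3-{[(2R)-3-(3,4-dihydroxyphenyl)-1-methoxy-1-oxopropan-2-yl]oxy}-3-oxoprop-1-en-1-yl]phenoxy]acrylate | COC(=O)/C(=C/c1ccc(O)c(O)c1)Oc1cc(/C=C/C(=O)O[C@H](Cc2ccc(O)c(O)c2)C(=O)OC)ccc1O | target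

**Totals and risks**

Total step count: 11. Longest linear sequence: 6 steps (steps 1, 3, 4, 6, 10, 11 from 1; equally steps 2, 3, 4, 6, 10, 11 from 3).

Steps most likely to fail:

1. Step 6 (Heck arylation). Migratory insertion into the 1,1-disubstituted, donor- and acceptor-substituted alkene may be slow, so catalyst decay, radical polymerisation of the acrylate or hydrodebromination of the aryl bromide could compete, and the Z selectivity might be incomplete. The fallback sets out from 6 and 8 and comes back at 9, reversing the roles of the partners so that no alkene insertion is needed. Addition of Br2 to the enol ether alkene of 6 (CH2Cl2, −78 °C) would give methyl 2,3-dibromo-2-[5-formyl-2-(methoxymethoxy)phenoxy]propanoate F1. Treatment with Et3N in the same flask should eliminate HBr to give methyl (Z)-3-bromo-2-[5-formyl-2-(methoxymethoxy)phenoxy]acrylate F2. In parallel, Miyaura borylation of 8 (B2pin2, Pd(dppf)Cl2, KOAc, dioxane, 80 °C) would give 2-[3,4-bis(methoxymethoxy)phenyl]-4,4,5,5-tetramethyl-1,3,2-dioxaborolane F3. Suzuki–Miyaura coupling of F2 with F3 (Pd(PPh3)4, K2CO3, dioxane–H2O, 70 °C) should then give 9 with retention of the vinyl bromide geometry. If some E bromide is carried through, the coupled product could be equilibrated to the more stable Z isomer with catalytic iodine.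

2. Step 3 (carbenoid O–H insertion). The rhodium carbenoid could be intercepted by the formyl oxygen (carbonyl ylide formation leading to dioxolanes or epoxides) or could dimerise, in competition with insertion into the phenol O–H bond. The fallback sets out from 2 and comes back at 6, bypassing steps 2 to 4 and using no carbenoid. Phenol 2 (2 equiv) would be alkylated with methyl 2,3-dibromopropanoate (K2CO3, acetone, reflux). This proceeds through methyl 2-bromoacrylate formed in situ, oxa-Michael addition and SN2 displacement at the α-bromo ester, giving methyl 2,3-bis[5-formyl-2-(methoxymethoxy)phenoxy]propanoate F4. E1cB elimination of the β-aryloxide with DBU in THF should then give 6, returning one equivalent of 2 for recycling.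

3. Step 11 (global deprotection). Protic acid might hydrate the enol ether and break the ring B O–C(α) link, methanolysis might cleave the cinnamoyl ester, or acetal removal might stop at partially protected mixtures. The fallback sets out from 15 and comes back at 16 by an aprotic two-stage exchange. TMSBr (6 equiv, CH2Cl2, −30 °C) should convert the five MOM acetals into silyl ethers, giving the pentakis(trimethylsilyl) ether of the target F5 without free protic acid. Brief methanolysis (MeOH, NaHCO3-buffered, 0 °C) should then release the five phenols of 16 under near-neutral conditions.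

**Further compounds**

F1 | step 6 | methyl 2,3-dibromo-2-[5-formyl-2-(methoxymethoxy)phenoxy]propanoate | COC(=O)C(Br)(CBr)Oc1cc(C=O)ccc1OCOC
F2 | step 6 | methyl (Z)-3-bromo-2-[5-formyl-2-(methoxymethoxy)phenoxy]acrylate | COC(=O)/C(=C/Br)Oc1cc(C=O)ccc1OCOC
F3 | step 6 | 2-[3,4-bis(methoxymethoxy)phenyl]-4,4,5,5-tetramethyl-1,3,2-dioxaborolane | COCOc1ccc(cc1OCOC)B1OC(C)(C)C(C)(C)O1
F4 | step 3 | methyl 2,3-bis[5-formyl-2-(methoxymethoxy)phenoxy]propanoate | COC(=O)C(COc1cc(C=O)ccc1OCOC)Oc1cc(C=O)ccc1OCOC
F5 | step 11 | pentakis(trimethylsilyl) ether of the target | COC(=O)/C(=C/c1ccc(O[Si](C)(C)C)c(O[Si](C)(C)C)c1)Oc1cc(/C=C/C(=O)O[C@H](Cc2ccc(O[Si](C)(C)C)c(O[Si](C)(C)C)c2)C(=O)OC)ccc1O[Si](C)(C)C
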